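The numbers in the tables come from a simulation with made-up constants, and the scatter is random.

- A leftover carries amber: each substrate takes up 3 equivalents of reagent on the way to tris adduct, so the south-east run has 1.30 equiv beyond that count and amber 1.00 equiv, while green's 0.800 equiv falls 2.20 equiv short of it.

| flask | substrate | reagent | remark | time |
|---|---|---|---|---|
| north-east | 38 mM | 0.70 equiv | run made earlier |  |
| south | 38 mM | 1.9 equiv | run made earlier |  |
| south-east | 38 mM | 4.3 equiv | run made earlier |  |
| green | 38 mM | 0.800 equiv |  | 12 d |
| amber | 38 mM | 4.00 equiv |  | 12 d |

- north-east (time / d: tris adduct / %): 1.25: 3.1; 2.50: 4.8; 4.00: 3.4; 5.00: 6.1; 6.00: 5.3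
- south (time / d: tris adduct / %): 0.500: 34.7; 0.833: 38.2; 1.67: 39.5; 3.00: 39.4; 6.00: 37.4
- south-east (time / d: tris adduct / %): 0.500: 80.3; 0.833: 82.1; 1.67: 78.8; 3.00: 72.3; 6.00: 64.3

(standard deviation of a reading: 1 percentage point)

- a reading or a percentage of tris adduct counts all its forms, free or not

1. which of these holds the largest part of the substrate at the end of green (tetra adduct / single product / substrate / tris adduct / double product)
2. which of these holds the largest part of the substrate at the end of amber (tetra adduct / single product / substrate / tris adduct / double product)
3. final tris adduct in amber, as a percentage of the substrate charged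

- In the south-east run, tris adduct reads 82.1 % at 0.833 d and 64.3 % at 6.00 d, which two scattered readings put at a decay of 0.0473 /d.
- Assuming that decay exponential, with its constant proportional to the leftover as reckoned above, gives amber a loss clock, the time for tris adduct to fall by a factor of e, of 27.5 d.
- The south-east readings turn downward after 0.833 d, well inside that clock, so two times remain for amber, and 12 d against the clock gives a ratio of 0.437; starting amber from that south-east reading, my reckoning leaves 54.7 % tris adduct in amber at the end.
- The forecast names single product for green, tris adduct for amber and 55 %, holding that “nearly everything stops at single product” at the low charge.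

- Green ends with substrate at 61.0 %, single product at 11.0 % and reagent at 0 % of its charge. In amber, half of the turnover to tris adduct is done by 0.107 d; at the end, with reagent at 16.9 % of its charge, tris adduct stands at 54.1 %, crystals counted, of which 41.2 % are crystals, with tetra adduct at 32.3 % and isomer of the product at 13.6 %, where the 27.5 d clock had given 54.7 %.

    substrate + reagent → single product + by-product (k = 0.0685 /M/min)
    reagent + single product → double product + by-product (k = 0.418 /M/min)
    reagent + double product → tris adduct + by-product (k = 0.235 /M/min)
    reagent + tris adduct → tetra adduct + by-product (k = 0.00444 /M/min)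
    crystals ⇌ tris adduct, rate k5*(cs5 - [tris adduct]) while solid is left; crystals form when [tris adduct] > cs5 (solubility = 4.90 mM, k = 0.0521 /min)
    tris adduct ⇌ isomer of the product (K = 1.06, k = 0.00321 /min)

- A neighbour of amber charged with 16.0 equiv of reagent has a leftover of 13.0 equiv, so the 27.5 d clock shortens to 2.11 d and tris adduct reckons at 0.417 % at the end; that flask computes 0 %, with tetra adduct at >99.9 %.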